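**Retrosynthetic overview**
- The target comes from a trans-3-aroyl-4-benzyl-tetrahydrofuran by reagent-controlled ketone reduction (sets the carbinol centre) and desilylation.
- That ketone comes from a 1-aroyl-6-aryl-3-oxabicyclo[3.1.0]hexane by hydrogenolysis of the cyclopropane bond between the aryl-bearing and the acyl-bearing carbons, then α-epimerisation to trans.
- Key step: enantioselective gold-catalysed alkyne oxidation/cyclopropanation of an aryl-propargyl cinnamyl ether (a 1,6-enyne). The tetrahydrofuran ring and the cyclopropane close in the same operation.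
- The enyne is a Williamson ether of an (E)-cinnamyl alcohol and an arylpropargyl bromide, both made from one arylpropynol (Sonogashira of silyl-protected 4-bromo-2-methoxyphenol with propargyl alcohol).
- Ring order: both arenes are bought; tetrahydrofuran and cyclopropane form together in step 6; the cyclopropane is opened in step 7 and the tetrahydrofuran is kept.

Assumption: which antipode of the chiral ligand on gold gives (1R,5R,6S)-8 has to be confirmed on the first run; the route is written for the antipode that does.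

L* = N,N-bis(1-phenylethyl)dinaphtho[2,1-d:1',2'-f][1,3,2]dioxaphosphepin-4-amine (the diastereomer with both phenylethyl centres opposite in descriptor to the binaphthyl axis). TIPS = tri(propan-2-yl)silyl.

**Step 1**
Reactants: 1 4-bromo-2-methoxyphenol
Product: 2 (4-bromo-2-methoxyphenoxy)tri(propan-2-yl)silane
Conditions: TIPSCl, imidazole, DMF, rt
Reagents that add atoms: chlorotri(propan-2-yl)silane (TIPSCl), CC(C)[Si](Cl)(C(C)C)C(C)C
Why: Silyl ether protection of the phenol; the hindered aryl TIPS ether survives amine bases, hydride, NaH, hydrogenation and borane, and is removed by fluoride at the end.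

**Step 2**
Reactants: 2 (4-bromo-2-methoxyphenoxy)tri(propan-2-yl)silane; 3 prop-2-yn-1-ol
Product: 4 3-{3-methoxy-4-[tri(propan-2-yl)silyloxy]phenyl}prop-2-yn-1-ol
Conditions: Pd(PhCN)2Cl2 (3 mol %), [(t-Bu)3PH]BF4 (6 mol %), CuI (2 mol %), i-Pr2NH, dioxane, rt
Reagents that add atoms: none
Why: Sonogashira coupling; the bulky electron-rich P(t-Bu)3 ligand allows oxidative addition of the electron-rich aryl bromide at room temperature.

**Step 3**
Reactants: 4 3-{3-methoxy-4-[tri(propan-2-yl)silyloxy]phenyl}prop-2-yn-1-ol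
Product: 5 (2E)-3-{3-methoxy-4-[tri(propan-2-yl)silyloxy]phenyl}prop-2-en-1-ol
Conditions: NaAlH2(OCH2CH2OCH3)2, THF, 0 °C to rt; aq. KNaC4H4O6 work-up
Reagents that add atoms: none
Why: Alkoxide-directed trans-hydroalumination of a propargylic alcohol, then protonolysis, gives only the (E)-allylic alcohol.

**Step 4**
Reactants: 4 3-{3-methoxy-4-[tri(propan-2-yl)silyloxy]phenyl}prop-2-yn-1-ol
Product: 6 [4-(3-bromoprop-1-yn-1-yl)-2-methoxyphenoxy]tri(propan-2-yl)silane
Conditions: CBr4, PPh3, CH2Cl2, 0 °C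
Reagents that add atoms: tetrabromomethane, BrC(Br)(Br)Br
Why: Appel reaction; neutral conversion of the primary propargylic alcohol into the bromide without touching the silyl ether.

**Step 5**
Reactants: 5 (2E)-3-{3-methoxy-4-[tri(propan-2-yl)silyloxy]phenyl}prop-2-en-1-ol; 6 [4-(3-bromoprop-1-yn-1-yl)-2-methoxyphenoxy]tri(propan-2-yl)silane
Product: 7 3-{3-methoxy-4-[tri(propan-2-yl)silyloxy]phenyl}prop-2-yn-1-yl (2E)-3-{3-methoxy-4-[tri(propan-2-yl)silyloxy]phenyl}prop-2-en-1-yl ether (the 1,6-enyne)
Conditions: NaH, THF, 0 °C to rt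
Reagents that add atoms: none
Why: Williamson ether synthesis; the sodium alkoxide of 5 displaces the reactive primary propargylic bromide by SN2.

**Step 6 (key step)**
Reactants: 7 the 1,6-enyne
Product: 8 [(1R,5R,6S)-6-{3-methoxy-4-[tri(propan-2-yl)silyloxy]phenyl}-3-oxabicyclo[3.1.0]hexan-1-yl]{3-methoxy-4-[tri(propan-2-yl)silyloxy]phenyl}methanone (6-aryl exo, cis to the aroyl group on the cyclopropane)
Conditions: (L*)AuCl (5 mol %, antipode that gives (1R,5R,6S)-8), AgNTf2 (5 mol %), 8-methylquinoline N-oxide (1.5 equiv, slow addition), 4 Å MS, ClCH2CH2Cl, 0 °C to rt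
Reagents that add atoms: 8-methylquinoline N-oxide, Cc1cccc2ccc[n+]([O-])c12
Why: Gold-catalysed alkyne oxidation/intramolecular cyclopropanation of a 1,6-enyne: the N-oxide puts oxygen on the aryl-bearing alkyne carbon (favoured by aryl conjugation and by the electron-withdrawing propargylic oxygen), and the α-oxo gold carbenoid on the other carbon cyclopropanates the tethered styrene, closing the tetrahydrofuran and the cyclopropane together; the chiral phosphoramidite on gold selects the alkene face and so sets C5 (later C4 of the tetrahydrofuran), the only centre from this step that persists, since C6 becomes CH2 and C1 is re-equilibrated in step 7.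

**Step 7**
Reactants: 8 the bicyclic cyclopropyl ketone
Product: 10 {3-methoxy-4-[tri(propan-2-yl)silyloxy]phenyl}[(3R,4R)-4-{3-methoxy-4-[tri(propan-2-yl)silyloxy]benzyl}tetrahydrofuran-3-yl]methanone (trans), via cis-ketone 9 (not isolated)
Conditions: H2 (1 atm), 10% Pd/C, EtOAc, rt; filter; DBU (0.2 equiv), THF, rt
Reagents that add atoms: none
Why: Catalytic hydrogenolysis of a donor–acceptor cyclopropane cleaves only the C1–C6 bond, which is both benzylic and α to the ketone, turning C6 into the benzyl CH2; the new α-keto centre forms unselectively and DBU equilibrates cis-ketone 9 through the enolate to the more stable trans-ketone 10, while C4 is untouched.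

**Step 8**
Reactants: 10 the trans-ketone
Product: 12 4-{(R)-hydroxy[(3R,4R)-4-(4-hydroxy-3-methoxybenzyl)tetrahydrofuran-3-yl]methyl}-2-methoxyphenol (target), via bis-silyl carbinol 11 (not isolated)
Conditions: (S)-Me-CBS (0.5 equiv), BH3·SMe2, toluene, −30 °C; MeOH; then n-Bu4NF, AcOH, THF, 0 °C
Reagents that add atoms: none
Why: Corey–Bakshi–Shibata reduction under non-epimerising conditions: the (S)-oxazaborolidine delivers hydride to the face that gives the (R)-carbinol (aryl as the large group, as for acetophenone), overriding the Felkin preference of 10 for the 7-epimer; buffered fluoride desilylation then frees both phenols without ionising the p-hydroxybenzylic alcohol.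

**Compound list**
1 | 4-bromo-2-methoxyphenol | COc1cc(Br)ccc1O | starting material
2 | (4-bromo-2-methoxyphenoxy)tri(propan-2-yl)silane | COc1cc(Br)ccc1O[Si](C(C)C)(C(C)C)C(C)C | intermediate
3 | prop-2-yn-1-ol | OCC#C | starting material
4 | 3-{3-methoxy-4-[tri(propan-2-yl)silyloxy]phenyl}prop-2-yn-1-ol | COc1cc(C#CCO)ccc1O[Si](C(C)C)(C(C)C)C(C)C | intermediate
5 | (2E)-3-{3-methoxy-4-[tri(propan-2-yl)silyloxy]phenyl}prop-2-en-1-ol | COc1cc(/C=C/CO)ccc1O[Si](C(C)C)(C(C)C)C(C)C | intermediate
6 | [4-(3-bromoprop-1-yn-1-yl)-2-methoxyphenoxy]tri(propan-2-yl)silane | COc1cc(C#CCBr)ccc1O[Si](C(C)C)(C(C)C)C(C)C | intermediate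
7 | 3-{3-methoxy-4-[tri(propan-2-yl)silyloxy]phenyl}prop-2-yn-1-yl (2E)-3-{3-methoxy-4-[tri(propan-2-yl)silyloxy]phenyl}prop-2-en-1-yl ether | COc1cc(/C=C/COCC#Cc2ccc(O[Si](C(C)C)(C(C)C)C(C)C)c(OC)c2)ccc1O[Si](C(C)C)(C(C)C)C(C)C | intermediate
8 | [(1R,5R,6S)-6-{3-methoxy-4-[tri(propan-2-yl)silyloxy]phenyl}-3-oxabicyclo[3.1.0]hexan-1-yl]{3-methoxy-4-[tri(propan-2-yl)silyloxy]phenyl}methanone | O=C(c1ccc(O[Si](C(C)C)(C(C)C)C(C)C)c(OC)c1)[C@@]12COC[C@@H]1[C@H]2c1ccc(O[Si](C(C)C)(C(C)C)C(C)C)c(OC)c1 | intermediate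
9 | {3-methoxy-4-[tri(propan-2-yl)silyloxy]phenyl}[(3S,4R)-4-{3-methoxy-4-[tri(propan-2-yl)silyloxy]benzyl}tetrahydrofuran-3-yl]methanone (cis) | COc1cc(C[C@H]2COC[C@H]2C(=O)c2ccc(O[Si](C(C)C)(C(C)C)C(C)C)c(OC)c2)ccc1O[Si](C(C)C)(C(C)C)C(C)C | intermediate
10 | {3-methoxy-4-[tri(propan-2-yl)silyloxy]phenyl}[(3R,4R)-4-{3-methoxy-4-[tri(propan-2-yl)silyloxy]benzyl}tetrahydrofuran-3-yl]methanone (trans) | COc1cc(C[C@H]2COC[C@@H]2C(=O)c2ccc(O[Si](C(C)C)(C(C)C)C(C)C)c(OC)c2)ccc1O[Si](C(C)C)(C(C)C)C(C)C | intermediate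
11 | (R)-{3-methoxy-4-[tri(propan-2-yl)silyloxy]phenyl}[(3R,4R)-4-{3-methoxy-4-[tri(propan-2-yl)silyloxy]benzyl}tetrahydrofuran-3-yl]methanol | COc1cc(C[C@H]2COC[C@@H]2[C@@H](O)c2ccc(O[Si](C(C)C)(C(C)C)C(C)C)c(OC)c2)ccc1O[Si](C(C)C)(C(C)C)C(C)C | intermediate
12 | 4-{(R)-hydroxy[(3R,4R)-4-(4-hydroxy-3-methoxybenzyl)tetrahydrofuran-3-yl]methyl}-2-methoxyphenol | COc1cc(C[C@H]2COC[C@@H]2[C@@H](O)c2ccc(O)c(OC)c2)ccc1O | target

**Step count**
Total: 8 steps. Longest linear sequence: 7 steps (1, 2, 3 or 4, 5, 6, 7, 8).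

**Three steps most likely to fail, each with a fallback**

Step 6 (key step). Risks: 1,2-hydride shift of the carbenoid to an enone, over-oxidation to a 1,2-diketone, trapping of the benzylic cation by the alkyne-side arene, and insufficient enantioselectivity with the ether tether. Fallback: 7 is instead submitted to an enantioselective gold-catalysed hydroxycyclisation ((R)-DTBM-MeO-BIPHEP(AuCl)2, AgOTf, wet dioxane, rt). 5-exo-dig attack of the styrene on the activated alkyne with anti addition of water across the (E)-alkene gives the benzylidene carbinol (R)-[(3R,4E)-4-{3-methoxy-4-[tri(propan-2-yl)silyloxy]benzylidene}tetrahydrofuran-3-yl]{3-methoxy-4-[tri(propan-2-yl)silyloxy]phenyl}methanol F1, with the carbinol and C3 centres set stereospecifically. Hydroxyl-directed hydrogenation of the exocyclic alkene ([Ir(cod)(PCy3)(py)]PF6, H2, CH2Cl2) adds hydrogen on the face of the carbinol side chain and gives the trans compound 11, where the route is rejoined for the fluoride half of step 8.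

Step 8 (carbinol centre). Risk: the oxazaborolidine has to override the substrate's Felkin bias with an α-branched aryl ketone, so the diastereomer ratio may be modest. Fallback: switch to substrate control followed by inversion. From 10, LiBH(s-Bu)3 (THF, −78 °C) reduces under Felkin control to the (S)-carbinol (S)-{3-methoxy-4-[tri(propan-2-yl)silyloxy]phenyl}[(3R,4R)-4-{3-methoxy-4-[tri(propan-2-yl)silyloxy]benzyl}tetrahydrofuran-3-yl]methanol F2. A Mitsunobu reaction (4-nitrobenzoic acid, PPh3, DIAD, toluene, 0 °C) inverts it to the (R)-4-nitrobenzoate F3. Methanolysis (K2CO3, MeOH) gives 11, and the route is rejoined at the fluoride half of step 8.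

Step 7 (hydrogenolysis). Risks: over-reduction of the aryl ketone to the alcohol or methylene, and cleavage of the wrong cyclopropane bond. Fallback: from 8, single-electron reduction with SmI2 (2.2 equiv, THF/MeOH, −78 °C) forms the ketyl, which fragments to the benzylic radical; a second electron transfer and protonation give the same 9/10 mixture without hydrogen or palladium, and the route is rejoined at 10 after the DBU equilibration.

**Further compounds**
F1 | step 6 | (R)-[(3R,4E)-4-{3-methoxy-4-[tri(propan-2-yl)silyloxy]benzylidene}tetrahydrofuran-3-yl]{3-methoxy-4-[tri(propan-2-yl)silyloxy]phenyl}methanol | COc1cc(/C=C2/COC[C@@H]2[C@@H](O)c2ccc(O[Si](C(C)C)(C(C)C)C(C)C)c(OC)c2)ccc1O[Si](C(C)C)(C(C)C)C(C)C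
F0 | step 7 | none | none
F2 | step 8 | (S)-{3-methoxy-4-[tri(propan-2-yl)silyloxy]phenyl}[(3R,4R)-4-{3-methoxy-4-[tri(propan-2-yl)silyloxy]benzyl}tetrahydrofuran-3-yl]methanol | COc1cc(C[C@H]2COC[C@@H]2[C@H](O)c2ccc(O[Si](C(C)C)(C(C)C)C(C)C)c(OC)c2)ccc1O[Si](C(C)C)(C(C)C)C(C)C
F3 | step 8 | (R)-{3-methoxy-4-[tri(propan-2-yl)silyloxy]phenyl}[(3R,4R)-4-{3-methoxy-4-[tri(propan-2-yl)silyloxy]benzyl}tetrahydrofuran-3-yl]methyl 4-nitrobenzoate | COc1cc(C[C@H]2COC[C@@H]2[C@@H](OC(=O)c2ccc(cc2)[N+](=O)[O-])c2ccc(O[Si](C(C)C)(C(C)C)C(C)C)c(OC)c2)ccc1O[Si](C(C)C)(C(C)C)C(C)C
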